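All constants were drawn at random within sensible limits; no experiment stands behind them.

If you follow one D through a flask, it meets the same fork at every moment, and the odds there depend on how much free D stands around it.

    D → L, rate k1*[D]/(1 + ([D]/sat1)) (sat1 = 5.3 mM, k1 = 0.068 s⁻¹)
    2 D → D2 (k2 = 5.0 M⁻¹ s⁻¹)
    D → Q (k3 = 8.5 × 10⁻⁵ s⁻¹)
    D ⇌ Z (K4 = 0.32, k4 = 0.031 s⁻¹)
- alder: D 20 mM; time 2.0 min; a closed flask charged with all of it at once and left for 2.0 min
- maple: D 20 mM; one stirred flow tank at steady state, fed with the mixture as stated, mean residence time 2.0 min
- a species is counted by the D in it: one D2 counts as two
- a step written with two of one species runs at k times the square of its concentration and takes two of it each time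
- the stated concentrations are those of everything mixed, before any reaction; amounts are the same in each set-up
- run time (alder): 2.0 min
* the set-up with the highest amount of L at the outlet or at the end, in percent of the D put in ("none" if the first two lie within 2 percentage points) (alder / maple / none)
* amount of L at the outlet or at the end, in percent of the D put in, alder
* amount of L at the outlet or at the end, in percent of the D put in, maple

At free D concentration c, the chance that a D lost to L or by pairing at that moment goes to L (the instantaneous selectivity) is

p(c) = W/(W + c + c·c/S),

with S = 5.3 mM and W = 6.80 mM, the L constant over twice the pairing constant, since two D go each turn. Both paths take D equally fast where c + c·c/S = W, at 3.91 mM, the even-fork concentration c*.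

Alder starts far above it, where p is 6.65%, and then sweeps down. So, with Z left aside and the sweep taken to zero, its yield is the mean of p over the sweep. I bracket it with Simpson's rule in steps of 5.00 mM:

Z never forms (floor): 29.3%

Z always at equilibrium, which cuts the top of the sweep and stretches the mean by at most the factor 1.32 (ceiling): 38.7%

Maple has a single c, so try 1.96 mM, half of c*. There you can count on a net feed of at least 0.145 mM s⁻¹, while the two paths use 0.135 mM s⁻¹, less than the feed. The tank therefore stands above the trial value, which puts a floor of 58.3% under maple, above alder's ceiling. I commit to maple.

The forecast also says maple, with 60.8% for maple, above my floor, and 34.9% for alder, inside my bracket: “The tank wins because it keeps [D] low.”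

The simulation gives maple, with 34.5% for alder and 60.8% for maple. The maple tank holds D at 2.07 mM, below c*. Rebuilt from c*, p at that concentration is 70.2%. The outlet still carries 10.4% as D, plus Z from its tank balance, and applying p to the remainder gives 60.8% of the charge as L.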